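**Assumption:** the target is taken to mean exactly the constitution of the given SMILES string. Compounds 1, 3, 7, 10 and 12 are taken as purchased, 12 as its THF solution.

## The problem

The target 18 joins a flavonol, 3,7-dihydroxy-2-(4-methoxyphenyl)chromen-4-one (atoms unprimed, rings A and C), through C6 of its ring A to C3′ of ring B of a flavone. The flavone's 4′-methoxyphenyl ring B is primed and its 5″-hydroxy-7″-methoxychromenone is double-primed. There is no stereocentre, and the C6–C3′ axis has only two ortho substituents (7-OH and 4′-OMe), so it is not configurationally stable. Nothing has to be controlled in space; the problem is regiochemistry and the differentiation of six oxygen substituents. Three are free hydroxyls (O3, O7, O5″) and three are methyl ethers (anisyl, 4′, 7″), so the hydroxyls must travel under a mask that comes off without touching aryl methyl ethers. Flavonol ring A is 1,2,4,5-tetrasubstituted and has no oxygen at C5, which puts it outside the phloroglucinol-based flavonoid routes; the ketone for a chalcone route, a 5-aryl-2,4-dihydroxyacetophenone, would first have to be made. The two 4-pyranone rings open when hard nucleophiles add at C2 or C2″ at high temperature, the free 3-hydroxy-4-pyranone is easily oxidised in base, and any acid chloride on the way must coexist with a pyranone carbonyl. The enabling feature is that O1 sits on C8a, ortho to C4a, and O7 sits on C7, para to C4a, the carbon that bears the C4 carbonyl. Both C–O bonds are therefore at positions where an aryl ketone activates a C–F bond towards nucleophilic aromatic substitution. A 2,4-difluorobenzoyl unit can thus supply C4, ring A and the sites of both oxygens, while its position 5 (the future C6) carries the handle for the biaryl bond.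

## Retrosynthesis

**18 from 17.** The three free hydroxyls of 18 are traced back to benzyl ethers in 17, and the three O–benzyl bonds are cut together. Benzyl is preferred to methyl (selective demethylation next to three methyl ethers that must stay) and to silyl or acyl groups (unstable to the enolate and alkoxide chemistry ahead). The forward reaction is a single hydrogenolysis that leaves methyl ethers and pyranones alone.

**17 from 16.** The C7–O bond is cut to give the 7-fluoride 16; the benzyloxy group is to be delivered as its alkoxide. Carrying fluorine rather than oxygen through the annulation keeps ring A electron-poor when the ring closes. It also lets a commodity arene supply the substitution pattern. In 16 only one C–F bond is left, para to the C4 carbonyl, so the substitution has no regiochemical question. The forward reaction is an SNAr that must be faster than alkoxide addition to either pyranone.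

**16 from 9 and 13 (key disconnection).** Ring C is opened at C3–C4 and O1–C8a. This leads to the acid chloride 9 and the ketone 13, which reacts through its lithium enolate 14 and the diketone 15. Both flavonoid halves are complete before they meet, the 3-oxygen arrives already protected, and the ortho/para choice between the two fluorines is settled by intramolecularity. A chalcone/oxidation route to the flavonol would instead require a free phenol ortho to the ketone on a ring that has to be built first. The forward reaction must acylate carbon rather than oxygen and must leave the pyranone of 9 untouched.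

**9 from 8, and 8 from 6 and 7.** The acid chloride comes from the acid 8, whose biaryl bond C6–C3′ is cut to the boronate 6 and 5-bromo-2,4-difluorobenzoic acid 7. Boron is placed on the electron-rich anisole ring, where the C–B bond is stable. The halide stays on the electron-poor ring, where oxidative addition is fast and where an ortho-fluoroaryl boronate would protodeboronate. Coupling the free acid saves an ester protection and deprotection, and the carboxylate deactivates the fluorines towards hydroxide during the coupling.

**6 from 5, 4, 2 and 1.** The boronate comes from the bromide 5 by borylation. The flavone 5 is opened at O1″–C2″ and by oxidation level to the chalcone 4, which is cut at its enone double bond into acetophenone 2 and 3-bromo-4-methoxybenzaldehyde 3. The central anisole ring is thus bought with its bromine and methoxy group in place. Acetophenone 2 is the monobenzyl ether of the symmetrical 1, so the 5″-oxygen is masked at the start without a selectivity problem.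

**13 from 11 and 12, and 11 from 10.** The ketone is cut at the aryl–carbonyl bond to 4-methoxyphenylmagnesium bromide 12 and the N-methoxy-N-methylamide 11, which comes from benzyloxyacetyl chloride 10. A direct Friedel–Crafts route from 10 to 13 was rejected. Alkoxyacetyl chlorides decarbonylate under strong Lewis acids to give alkoxymethyl cations, and the same Lewis acids cleave benzyl ethers.

## Roads not taken

**Alternative 1:** Flavonol ring A is built from scratch. The 4-aryl-1-methoxy-1,3-bis(trimethylsilyloxy)diene A2 and but-3-yn-2-one A3 would combine in a [4+2] cycloaddition with loss of methanol to form C4a–C8a and C5–C6 and give the acetophenone A1.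
- Merits: A1 has exactly the 5-aryl-2,4-dihydroxyacetophenone pattern the classical route lacks, with O7 at the right oxidation level. The flavonol could then be finished by Claisen–Schmidt condensation and Algar–Flynn–Oyamada oxidation, which brings in O3 without a protecting group. In these respects it is better than the chosen plan: no fluoride has to be exchanged and no acid chloride has to coexist with a pyranone.
- Weak points: it spends its key step on a benzene ring that can be bought fully substituted. A2 has an aryl group on its nucleophilic terminus, which slows the first bond formation and leaves the regiochemistry to polarisation alone, and its partner A3 is a terminal ynone that polymerises easily. After A1 the whole flavone still has to be grown from an aryl bromide, and two different acetophenone condensations must be kept apart.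
- Comparison: the chosen plan answers with convergence. Both heterocycles are complete at or before the key step, and ring A comes from 7 with its pattern fixed.

**Alternative 2:** Flavone ring B is made by an inverse-demand [4+2] cycloaddition of methyl coumalate A5 with the flavonol-6-yl methoxyacetylene A6. Loss of CO2 would form C2′–C3′ and C4′–C5′ and give the benzoate A4.
- Merits: the biaryl bond exists before ring B is made, so no hindered cross-coupling is needed for it, and the regiochemistry of cycloadditions between the coumalate A5 and ynol ethers is dependable. This avoids the protodeboronation risk of an ortho-methoxy boronate, a real advantage over the chosen Suzuki coupling.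
- Weak points: A6 needs the complete protected flavonol with a C6 halide and then an alkynyl ether, which is a labile, easily hydrated group. A palladium step is therefore still required, only with a less stable partner. After A4 the flavone pyranone must still be built from the ester by hydrolysis, aroylation of 2, Baker–Venkataraman shift and acid cyclodehydration, which endangers the peri benzyl ether. The route is linear, with the flavonol carried through every step.
- Comparison: the chosen plan couples two stable, separately prepared partners and builds no ring that commerce supplies.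

**Alternative 3:** The central anisole ring is formed by electrocyclisation. The 3,5-dienoic acid A8, heated with acetic anhydride and NaOAc, would give a dienylketene that closes C3′–C4′ and delivers the aryl acetate A7.
- Merits: the ring is made without any metal, from cheap reagents, with the C4′ oxygen and the C3′ aryl fixed by connectivity. In cost of goods for the biaryl it is better than two palladium steps.
- Weak points: A8 must have the (3E) geometry that puts the ketene and styryl arms on the same side, which is a stereochemical problem of its own. A7 carries an acetate where a methyl ether is needed. Its resorcinol ring has neither C4 nor a differentiated ortho hydroxyl, so ring A must be acylated under Lewis acids that threaten benzyl ethers. Both pyranone rings are still to be built after the key step.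
- Comparison: the chosen plan buys this ring as 3 and uses its key step on ring C, which must be made in any case.

Key step: step 9

## Route

Step 1
Reactants: 1 1-(2,6-dihydroxy-4-methoxyphenyl)ethanone
Product: 2 1-[2-(benzyloxy)-6-hydroxy-4-methoxyphenyl]ethanone
Conditions: BnBr (1.05 equiv), K2CO3, acetone, reflux
Reagents that add atoms: benzyl bromide, BrCc1ccccc1
Why: Williamson ether synthesis; the two hydroxyls of 1 are equivalent, and after the first alkylation the remaining one is held in a hydrogen bond to the ketone and is much less nucleophilic, so monoalkylation should dominate.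

Step 2
Reactants: 2 1-[2-(benzyloxy)-6-hydroxy-4-methoxyphenyl]ethanone; 3 3-bromo-4-methoxybenzaldehyde
Product: 4 (E)-1-[2-(benzyloxy)-6-hydroxy-4-methoxyphenyl]-3-(3-bromo-4-methoxyphenyl)prop-2-en-1-one
Conditions: KOH (aq), EtOH, rt
Reagents that add atoms: none
Why: Claisen–Schmidt condensation of a methyl ketone with a non-enolisable aldehyde; E1cB dehydration of the aldol gives the conjugated E-enone, a standard entry to 2′-hydroxychalcones.

Step 3
Reactants: 4 (E)-1-[2-(benzyloxy)-6-hydroxy-4-methoxyphenyl]-3-(3-bromo-4-methoxyphenyl)prop-2-en-1-one
Product: 5 5-(benzyloxy)-2-(3-bromo-4-methoxyphenyl)-7-methoxy-4H-chromen-4-one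
Conditions: I2 (10 mol %), DMSO, 120 °C
Reagents that add atoms: none
Why: Oxidative cyclisation of a 2′-hydroxychalcone: oxa-Michael closure, α-iodination and loss of HI give the flavone, and DMSO reoxidises HI to I2; the free phenol closes the ring, so the benzyl ether ends up at C5″.

Step 4
Reactants: 5 5-(benzyloxy)-2-(3-bromo-4-methoxyphenyl)-7-methoxy-4H-chromen-4-one
Product: 6 5-(benzyloxy)-7-methoxy-2-[4-methoxy-3-(4,4,5,5-tetramethyl-1,3,2-dioxaborolan-2-yl)phenyl]-4H-chromen-4-one
Conditions: B2pin2, PdCl2(dppf) (5 mol %), KOAc, 1,4-dioxane, 90 °C
Reagents that add atoms: bis(pinacolato)diboron, CC1(C)OB(OC1(C)C)B1OC(C)(C)C(C)(C)O1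
Why: Miyaura borylation: oxidative addition of the C–Br bond to zerovalent palladium, acetate-assisted transmetalation with the diboron and reductive elimination; the weak base KOAc keeps the product boronate from coupling with unreacted bromide.

Step 5
Reactants: 6 5-(benzyloxy)-7-methoxy-2-[4-methoxy-3-(4,4,5,5-tetramethyl-1,3,2-dioxaborolan-2-yl)phenyl]-4H-chromen-4-one; 7 5-bromo-2,4-difluorobenzoic acid
Product: 8 5-[5-(5-benzyloxy-7-methoxy-4-oxo-4H-chromen-2-yl)-2-methoxyphenyl]-2,4-difluorobenzoic acid
Conditions: PdCl2(dppf) (5 mol %), K2CO3, 1,4-dioxane/H2O, 85 °C; then aq HCl to pH 2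
Reagents that add atoms: none
Why: Suzuki–Miyaura coupling; the electron-poor bromide adds quickly to zerovalent palladium, the biaryl has only two ortho substituents, and 7 reacts as its carboxylate, which deactivates both C–F bonds towards hydroxide. The acid should be separable from neutral by-products by extraction into base and precipitation with acid.

Step 6
Reactants: 8 5-[5-(5-benzyloxy-7-methoxy-4-oxo-4H-chromen-2-yl)-2-methoxyphenyl]-2,4-difluorobenzoic acid
Product: 9 5-[5-(5-benzyloxy-7-methoxy-4-oxo-4H-chromen-2-yl)-2-methoxyphenyl]-2,4-difluorobenzoyl chloride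
Conditions: 1-chloro-N,N,2-trimethylprop-1-en-1-amine (1.2 equiv), CH2Cl2, 0 °C to rt; evaporate, triturate with dry hexane, use crude
Reagents that add atoms: 1-chloro-N,N,2-trimethylprop-1-en-1-amine, CC(C)=C(Cl)N(C)C
Why: Acid chloride formation with an α-chloroenamine under neutral conditions; no HCl or chloroiminium salt is present that could turn the pyranone carbonyl into a 4-chlorobenzopyrylium salt, and the only by-product is a neutral amide that is washed out.

Step 7
Reactants: 10 benzyloxyacetyl chloride
Product: 11 2-(benzyloxy)-N-methoxy-N-methylacetamide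
Conditions: MeNH(OMe)·HCl, K2CO3, CH2Cl2/H2O, 0 °C to rt
Reagents that add atoms: N,O-dimethylhydroxylamine hydrochloride, CNOC.Cl
Why: Schotten–Baumann acylation of the amine set free by K2CO3; it gives the Weinreb amide without a Lewis acid that would touch the benzyl ether.

Step 8
Reactants: 11 2-(benzyloxy)-N-methoxy-N-methylacetamide; 12 4-methoxyphenylmagnesium bromide
Product: 13 2-(benzyloxy)-1-(4-methoxyphenyl)ethanone
Conditions: THF, 0 °C; then 1 M HCl
Reagents that add atoms: none
Why: Weinreb ketone synthesis; the five-membered magnesium chelate of the tetrahedral adduct persists until the acidic quench, so the aryl group adds only once and the ketone is formed with fixed regiochemistry.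

Step 9
Reactants: 13 2-(benzyloxy)-1-(4-methoxyphenyl)ethanone; 9 5-[5-(5-benzyloxy-7-methoxy-4-oxo-4H-chromen-2-yl)-2-methoxyphenyl]-2,4-difluorobenzoyl chloride
Product: 16 3-(benzyloxy)-6-[5-(5-benzyloxy-7-methoxy-4-oxo-4H-chromen-2-yl)-2-methoxyphenyl]-7-fluoro-2-(4-methoxyphenyl)-4H-chromen-4-one, via lithium enolate 14 (not isolated), via 2-benzyloxy-1,3-diketone 15 (not isolated)
Conditions: LiN(SiMe3)2 (2.0 equiv), 13 (2.1 equiv), THF, −78 °C; 9 (1.0 equiv) in THF, −78 to 0 °C; AcOH (1.0 equiv), evaporate; K2CO3, DMF, 60 °C
Reagents that add atoms: none
Why: Tandem enolate C-aroylation and intramolecular nucleophilic aromatic substitution, the oxygen counterpart of Grohe-type cycloaracylation and a known one-pot route from ketone enolates and 2-fluorobenzoyl chlorides to chromones and flavones. The chelated Z-enolate 14 adds to the acid chloride and chloride leaves, forming C3–C4; the second equivalent of 14 removes the acidic C2 proton of diketone 15 and also moves any O-acylated material to carbon, because an enol ester is itself an acyl donor towards 14 and the diketonate is the thermodynamic sink. After neutralisation, K2CO3 regenerates the diketonate, whose anisyl-side oxygen adds to the fluorine-bearing carbon ortho to the aroyl carbonyl; the Meisenheimer intermediate, stabilised by that carbonyl, expels fluoride and the O1–C8a bond is formed. Ring C closes as a six-membered ring by intramolecular addition–elimination at an sp2 carbon; the other diketone oxygen could only form a four-membered ring, so one constitution results. No stereocentre is created, and the stereocentre of 15 at C2 disappears on closure. Ortho-over-para selectivity rests on intramolecularity: the para fluorine can react only intermolecularly, which the weak base K2CO3, the absence of strong nucleophiles after the acetic acid quench and moderate dilution suppress, so it survives as the latent 7-oxygen. Chemoselectivity over the pyranone of 9 rests on the much higher electrophilicity of the acid chloride at −78 °C and on the slight excess of ketone over LiN(SiMe3)2, which leaves no free amide base.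

Step 10
Reactants: 16 3-(benzyloxy)-6-[5-(5-benzyloxy-7-methoxy-4-oxo-4H-chromen-2-yl)-2-methoxyphenyl]-7-fluoro-2-(4-methoxyphenyl)-4H-chromen-4-one
Product: 17 3,7-bis(benzyloxy)-6-[5-(5-benzyloxy-7-methoxy-4-oxo-4H-chromen-2-yl)-2-methoxyphenyl]-2-(4-methoxyphenyl)-4H-chromen-4-one
Conditions: BnOH (1.6 equiv), NaH (1.5 equiv), DMF, 0 to 50 °C
Reagents that add atoms: benzyl alcohol, OCc1ccccc1
Why: Nucleophilic aromatic substitution by sodium benzyl oxide at the only C–F bond, which is para to the C4 carbonyl and therefore gives a carbonyl-stabilised Meisenheimer intermediate; the slight excess of alcohol over hydride leaves no free hydride, and the new ether is of the same kind as the two already present.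

Step 11
Reactants: 17 3,7-bis(benzyloxy)-6-[5-(5-benzyloxy-7-methoxy-4-oxo-4H-chromen-2-yl)-2-methoxyphenyl]-2-(4-methoxyphenyl)-4H-chromen-4-one
Product: 18 6-[5-(5-hydroxy-7-methoxy-4-oxo-4H-chromen-2-yl)-2-methoxyphenyl]-3,7-dihydroxy-2-(4-methoxyphenyl)-4H-chromen-4-one
Conditions: H2 (1 atm), 10% Pd/C, THF/MeOH, rt
Reagents that add atoms: none
Why: Catalytic hydrogenolysis of three benzyl ethers in one operation; aryl methyl ethers are inert, and the pyranone C2=C3 bonds, part of vinylogous ester systems, are not reduced at one atmosphere and room temperature.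

## Compound list

1 | 1-(2,6-dihydroxy-4-methoxyphenyl)ethanone | CC(=O)c1c(O)cc(OC)cc1O | starting material
2 | 1-[2-(benzyloxy)-6-hydroxy-4-methoxyphenyl]ethanone | CC(=O)c1c(O)cc(OC)cc1OCc1ccccc1 | intermediate
3 | 3-bromo-4-methoxybenzaldehyde | COc1ccc(C=O)cc1Br | starting material
4 | (E)-1-[2-(benzyloxy)-6-hydroxy-4-methoxyphenyl]-3-(3-bromo-4-methoxyphenyl)prop-2-en-1-one | COc1ccc(/C=C/C(=O)c2c(O)cc(OC)cc2OCc2ccccc2)cc1Br | intermediate
5 | 5-(benzyloxy)-2-(3-bromo-4-methoxyphenyl)-7-methoxy-4H-chromen-4-one | COc1ccc(-c2cc(=O)c3c(OCc4ccccc4)cc(OC)cc3o2)cc1Br | intermediate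
6 | 5-(benzyloxy)-7-methoxy-2-[4-methoxy-3-(4,4,5,5-tetramethyl-1,3,2-dioxaborolan-2-yl)phenyl]-4H-chromen-4-one | COc1ccc(-c2cc(=O)c3c(OCc4ccccc4)cc(OC)cc3o2)cc1B1OC(C)(C)C(C)(C)O1 | intermediate
7 | 5-bromo-2,4-difluorobenzoic acid | OC(=O)c1cc(Br)c(F)cc1F | starting material
8 | 5-[5-(5-benzyloxy-7-methoxy-4-oxo-4H-chromen-2-yl)-2-methoxyphenyl]-2,4-difluorobenzoic acid | OC(=O)c1cc(-c2cc(-c3cc(=O)c4c(OCc5ccccc5)cc(OC)cc4o3)ccc2OC)c(F)cc1F | intermediate
9 | 5-[5-(5-benzyloxy-7-methoxy-4-oxo-4H-chromen-2-yl)-2-methoxyphenyl]-2,4-difluorobenzoyl chloride | O=C(Cl)c1cc(-c2cc(-c3cc(=O)c4c(OCc5ccccc5)cc(OC)cc4o3)ccc2OC)c(F)cc1F | intermediate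
10 | benzyloxyacetyl chloride | O=C(Cl)COCc1ccccc1 | starting material
11 | 2-(benzyloxy)-N-methoxy-N-methylacetamide | CON(C)C(=O)COCc1ccccc1 | intermediate
12 | 4-methoxyphenylmagnesium bromide | COc1ccc([Mg]Br)cc1 | starting material
13 | 2-(benzyloxy)-1-(4-methoxyphenyl)ethanone | COc1ccc(cc1)C(=O)COCc1ccccc1 | intermediate
14 | lithium (Z)-2-(benzyloxy)-1-(4-methoxyphenyl)ethen-1-olate | [Li]O/C(=C\OCc1ccccc1)c1ccc(OC)cc1 | intermediate (not isolated)
15 | 2-(benzyloxy)-1-{5-[5-(5-benzyloxy-7-methoxy-4-oxo-4H-chromen-2-yl)-2-methoxyphenyl]-2,4-difluorophenyl}-3-(4-methoxyphenyl)propane-1,3-dione (racemic at C2, enolisable) | COc1ccc(cc1)C(=O)C(OCc1ccccc1)C(=O)c1cc(-c2cc(-c3cc(=O)c4c(OCc5ccccc5)cc(OC)cc4o3)ccc2OC)c(F)cc1F | intermediate (not isolated)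
16 | 3-(benzyloxy)-6-[5-(5-benzyloxy-7-methoxy-4-oxo-4H-chromen-2-yl)-2-methoxyphenyl]-7-fluoro-2-(4-methoxyphenyl)-4H-chromen-4-one | COc1ccc(cc1)-c1oc2cc(F)c(cc2c(=O)c1OCc1ccccc1)-c1cc(ccc1OC)-c1cc(=O)c2c(OCc3ccccc3)cc(OC)cc2o1 | intermediate
17 | 3,7-bis(benzyloxy)-6-[5-(5-benzyloxy-7-methoxy-4-oxo-4H-chromen-2-yl)-2-methoxyphenyl]-2-(4-methoxyphenyl)-4H-chromen-4-one | COc1ccc(cc1)-c1oc2cc(OCc3ccccc3)c(cc2c(=O)c1OCc1ccccc1)-c1cc(ccc1OC)-c1cc(=O)c2c(OCc3ccccc3)cc(OC)cc2o1 | intermediate
18 | 6-[5-(5-hydroxy-7-methoxy-4-oxo-4H-chromen-2-yl)-2-methoxyphenyl]-3,7-dihydroxy-2-(4-methoxyphenyl)-4H-chromen-4-one | COc1ccc(-c2oc3cc(O)c(-c4cc(-c5cc(=O)c6c(O)cc(OC)cc6o5)ccc4OC)cc3c(=O)c2O)cc1 | target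

## Step count and risks

Total: 11 steps. Longest linear sequence: 9 steps (steps 1, 2, 3, 4, 5, 6, 9, 10, 11, from 1). The ketone branch (steps 7 and 8) joins at step 9.

**Step 9 (key step).** The acylation may be diverted in several ways:
- the large acid chloride may dissolve slowly at −78 °C and meet the enolate only on warming;
- O-acylation may not be fully returned to carbon;
- the enolate may add to C2″ of the pyranone;
- an intermolecular substitution at the para fluorine may compete during ring closure.

Fallback: run the annulation on the small bromo acid chloride and form the biaryl bond afterwards. Acid 7 is converted with the same chloroenamine into 5-bromo-2,4-difluorobenzoyl chloride F1. Acylation of enolate 14 (from 13) gives 2-(benzyloxy)-1-(5-bromo-2,4-difluorophenyl)-3-(4-methoxyphenyl)propane-1,3-dione F2. K2CO3 in DMF closes it to 3-(benzyloxy)-6-bromo-7-fluoro-2-(4-methoxyphenyl)-4H-chromen-4-one F3. Suzuki–Miyaura coupling of F3 with boronate 6 (PdCl2(dppf), K3PO4, dioxane with a little water) returns to the route at 16. The same bonds and the same ring are formed, but no pyranone is present during acylation.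

**Step 10.** Substitution at C7 may be slow, since it is flanked by the C6 aryl group and activated only by a vinylogous ester carbonyl. Benzyl oxide may then add to C2 or C2″ and open a pyranone ring. Fallback: use an oxygen nucleophile of much lower basicity that delivers the phenol itself. From 16, acetohydroxamic acid and K2CO3 in DMSO at 80 °C should give by SNAr the N-aryloxyacetamide N-{[3-(benzyloxy)-6-[5-(5-benzyloxy-7-methoxy-4-oxo-4H-chromen-2-yl)-2-methoxyphenyl]-2-(4-methoxyphenyl)-4-oxo-4H-chromen-7-yl]oxy}acetamide F4. F4 fragments in a Lossen-type step to 3-(benzyloxy)-6-[5-(5-benzyloxy-7-methoxy-4-oxo-4H-chromen-2-yl)-2-methoxyphenyl]-7-hydroxy-2-(4-methoxyphenyl)-4H-chromen-4-one F5. Hydrogenolysis of F5 under the conditions of step 11 returns to the route at 18.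

**Step 3.** Hydrogen iodide formed at 120 °C may remove the peri benzyl ether, or iodine may substitute the electron-rich resorcinol ring. Fallback: separate ring closure from oxidation. From 4, NaOAc in refluxing EtOH should give by oxa-Michael addition the racemic flavanone 5-(benzyloxy)-2-(3-bromo-4-methoxyphenyl)-7-methoxychroman-4-one F6. Dehydrogenation of F6 with DDQ in dioxane at reflux returns to the route at 5.

**Step 5.** Protodeboronation of the ortho-methoxy boronate may outrun transmetalation, because the halide partner, as its carboxylate, stays largely in the aqueous phase. Hydroxide attack on an activated fluorine is a lesser risk. Fallback: couple a neutral ester. From 7, Boc2O and DMAP in t-BuOH give tert-butyl 5-bromo-2,4-difluorobenzoate F7. Coupling of F7 with 6 (PdCl2(dppf), K3PO4, dioxane with a little water) gives tert-butyl 5-[5-(5-benzyloxy-7-methoxy-4-oxo-4H-chromen-2-yl)-2-methoxyphenyl]-2,4-difluorobenzoate F8. Acidolysis of F8 with CF3CO2H in CH2Cl2 returns to the route at 8 without any hydroxide.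

**Step 11.** Debenzylation may stop part-way because partly deprotected intermediates precipitate on the catalyst, and forcing the reaction may reduce a pyranone C2=C3 bond. Fallback: cleave the benzyl ethers by a Lewis acid instead of hydrogen. From 17, BCl3 with pentamethylbenzene as cation scavenger in CH2Cl2 at −78 °C should give 18 directly. No methyl ether lies peri to a carbonyl, so the methyl ethers should survive. No new compound is made.

## Further compounds

F1 | step 9 | 5-bromo-2,4-difluorobenzoyl chloride | O=C(Cl)c1cc(Br)c(F)cc1F
F2 | step 9 | 2-(benzyloxy)-1-(5-bromo-2,4-difluorophenyl)-3-(4-methoxyphenyl)propane-1,3-dione (racemic) | COc1ccc(cc1)C(=O)C(OCc1ccccc1)C(=O)c1cc(Br)c(F)cc1F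
F3 | step 9 | 3-(benzyloxy)-6-bromo-7-fluoro-2-(4-methoxyphenyl)-4H-chromen-4-one | COc1ccc(cc1)-c1oc2cc(F)c(Br)cc2c(=O)c1OCc1ccccc1
F4 | step 10 | N-{[3-(benzyloxy)-6-[5-(5-benzyloxy-7-methoxy-4-oxo-4H-chromen-2-yl)-2-methoxyphenyl]-2-(4-methoxyphenyl)-4-oxo-4H-chromen-7-yl]oxy}acetamide | COc1ccc(cc1)-c1oc2cc(ONC(C)=O)c(cc2c(=O)c1OCc1ccccc1)-c1cc(ccc1OC)-c1cc(=O)c2c(OCc3ccccc3)cc(OC)cc2o1
F5 | step 10 | 3-(benzyloxy)-6-[5-(5-benzyloxy-7-methoxy-4-oxo-4H-chromen-2-yl)-2-methoxyphenyl]-7-hydroxy-2-(4-methoxyphenyl)-4H-chromen-4-one | COc1ccc(cc1)-c1oc2cc(O)c(cc2c(=O)c1OCc1ccccc1)-c1cc(ccc1OC)-c1cc(=O)c2c(OCc3ccccc3)cc(OC)cc2o1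
F6 | step 3 | 5-(benzyloxy)-2-(3-bromo-4-methoxyphenyl)-7-methoxychroman-4-one (racemic) | COc1ccc(C2CC(=O)c3c(OCc4ccccc4)cc(OC)cc3O2)cc1Br
F7 | step 5 | tert-butyl 5-bromo-2,4-difluorobenzoate | CC(C)(C)OC(=O)c1cc(Br)c(F)cc1F
F8 | step 5 | tert-butyl 5-[5-(5-benzyloxy-7-methoxy-4-oxo-4H-chromen-2-yl)-2-methoxyphenyl]-2,4-difluorobenzoate | CC(C)(C)OC(=O)c1cc(-c2cc(-c3cc(=O)c4c(OCc5ccccc5)cc(OC)cc4o3)ccc2OC)c(F)cc1F
F0 | step 11 | none | none
A1 | alternative 1 | 1-[5-(5-bromo-2-methoxyphenyl)-2,4-dihydroxyphenyl]ethanone | CC(=O)c1cc(-c2cc(Br)ccc2OC)c(O)cc1O
A2 | alternative 1 | 4-(5-bromo-2-methoxyphenyl)-1-methoxy-1,3-bis(trimethylsilyloxy)buta-1,3-diene (double-bond geometry not defined) | COC(O[Si](C)(C)C)=CC(O[Si](C)(C)C)=Cc1cc(Br)ccc1OC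
A3 | alternative 1 | but-3-yn-2-one | CC(=O)C#C
A4 | alternative 2 | methyl 3-[3,7-bis(benzyloxy)-2-(4-methoxyphenyl)-4-oxo-4H-chromen-6-yl]-4-methoxybenzoate | COC(=O)c1ccc(OC)c(c1)-c1cc2c(=O)c(OCc3ccccc3)c(-c3ccc(OC)cc3)oc2cc1OCc1ccccc1
A5 | alternative 2 | methyl coumalate (methyl 2-oxo-2H-pyran-5-carboxylate) | COC(=O)c1ccc(=O)oc1
A6 | alternative 2 | 3,7-bis(benzyloxy)-6-(methoxyethynyl)-2-(4-methoxyphenyl)-4H-chromen-4-one | COC#Cc1cc2c(=O)c(OCc3ccccc3)c(-c3ccc(OC)cc3)oc2cc1OCc1ccccc1
A7 | alternative 3 | methyl 4-acetoxy-3-[2,4-bis(benzyloxy)phenyl]benzoate | COC(=O)c1ccc(OC(C)=O)c(c1)-c1ccc(OCc2ccccc2)cc1OCc1ccccc1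
A8 | alternative 3 | (3E,5E)-6-[2,4-bis(benzyloxy)phenyl]-4-(methoxycarbonyl)hexa-3,5-dienoic acid | OC(=O)C/C=C(C(=O)OC)\C=C\c1ccc(OCc2ccccc2)cc1OCc1ccccc1
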